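Item one at the meeting was the leftover: how much electrophile still stands at the end of these flasks, where a solid base is meant to take up the acid set free as electrophile and nucleophile give product.

| setting | alpha | gamma | delta |
|---|---|---|---|
| electrophile | 0.050 M | 0.050 M | 0.050 M |
| nucleophile | 1.70 equiv | 1.30 equiv | 1.00 equiv |
| solid base | 1.10 equiv | 1.10 equiv | 1.10 equiv |
| protic impurity | 0.0500 M | 0.0500 M | 0.0500 M |
| time | 10 min | 10 min | 10 min |

1. part of the electrophile that has reacted at the end, alpha
2. part of the electrophile that has reacted at the end, gamma
3. part of the electrophile that has reacted at the end, delta
4. what raising the equivalents of nucleophile from its lowest to its highest value here does to the part of the electrophile that has reacted (changes below 5 percentage points count as none) (no change / it rises / it falls)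

- solid, in amounts per volume of the solution: solid base
- at the start none of the solid base is in solution
- run time (alpha): 10 min

    protic impurity + free base → quenched reagent (k1 = 1.27 /M/min)
    electrophile + nucleophile → acid set free + product (k2 = 2.29 /M/min)
    nucleophile + acid set free ⇌ protonated nucleophile, settled at all times (K3 = 1100 /M)
    acid set free + free base ⇌ salt of the base, settled at all times (K4 = 49.6 /M)
    nucleophile ⇌ dormant form (K5 = 2.15, k5 = 0.249 /min)
    solid base ⇌ free base, rate k6*(cs6 - [free base]) while solid is left; crystals form when [free base] > cs6 (cs6 = 1.6 mM, k6 = 0.138 /min)

I argued first that the base falls behind. Dissolving at full driving force, the solid delivers 0.221 mM/min, while delta, the leanest flask, opens by making acid at 5.73 mM/min, so acid outruns base.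

I added that dissolved base also loses the contest for the acid. The nucleophile's pull, equilibrium constant times concentration, is 55 as charged in delta, against 0.0794 for free base at its solubility.

Early on each product therefore costs a second nucleophile, held as protonated nucleophile. I proposed to count that price as a yardstick, giving 85.0% for alpha, 65.0% for gamma and 50.0% for delta. This is the two-for-one mark, half the nucleophile equivalents read as a conversion; it is an estimate, not a ceiling. Each mark stands below full conversion, so on this count nucleophile is the limiting reagent.

I conceded that a mark has no clock in it. The dormant form fills with a relaxation half-life of 1.90 min in gamma, shorter than the run, and takes nucleophile away from the coupling. I therefore committed to conversions below the marks and to a rise, since the marks differ by 35 percentage points, more than the 5 points that counts.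

The forecast was then read out: 46%, 37% and 30%, trend it rises, on the ground that “each product ties up a second nucleophile as its protonated form”.

The simulation gives 44.4%, 35.6% and 28.4%; the trend is it rises, by 16 points. The forecast is right on each count.

Gamma ends at 0.548 of its mark of 65.0%, holding 0.0159 M of protonated nucleophile, with solid base at 97.5% of its charge. A neighbour of gamma has electrophile raised to 0.20 M and the equivalents held, so its mark is again 65.0%. The opening acid rate of that neighbour is 119 mM/min, against the same 0.221 mM/min of base. That neighbour ends at 56.1%, which is 0.863 of the mark, with 0.101 M of protonated nucleophile and solid base at 99.3% of its charge.

The numbers of this flask are invented; the flask was simulated.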